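The retrosynthesis first takes the C6–C7 alkene back to a saturated ketone, then cuts the cyclohexanone ring at C7a–C7 and C3a–C4 into a 4-farnesylbutenolide and methyl vinyl ketone, and last cuts the butenolide–farnesyl C1' bond into a stannylbutenolide and farnesyl bromide (farnesyl = (2E,6E)-3,7,11-trimethyldodeca-2,6,10-trien-1-yl throughout).
Enabling feature (benzofuran-2,5-dione numbering: O1, lactone C2=O, C3, quaternary C3a carrying farnesyl C1', C4, ketone C5, alkene C6=C7, carbinol C7a): the two ring-fusion atoms are the gamma carbon (C7a, donor) and the beta carbon (C3a, acceptor) of the lactone ring seen as a butenolide, and they face the acceptor end (C7) and the donor end (C4) of the four-carbon enone unit C7–C6–C5–C4.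
Forward: bromobutenolide 1 is stannylated to 2 and joined to farnesyl bromide 3 to give butenolide 4, so the chain is attached to the preformed lactone ring; 4 and methyl vinyl ketone 5 are annulated through mono-adduct 6 to the cis-fused keto lactone 7, which closes the carbocycle; 7 is dehydrogenated through silyl enol ether 8 to target 9.
Stereochemistry: C7a (R) comes from the chiral primary amine catalyst in the first Michael addition; C3a (R) follows from C7a because the tether can only close cis; the 2E,6E alkenes are bought with farnesyl bromide and are not touched.

Key step: step 3

Assumption: the quinine-derived amine is taken to give the 7aR sense of induction; if the opposite face is preferred, the pseudoenantiomeric 9-amino-9-deoxy-epi-quinidine would be used with nothing else changed.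

Step 1
Reactants: 1 4-bromofuran-2(5H)-one
Product: 2 4-(tributylstannyl)furan-2(5H)-one
Conditions: (Bu3Sn)2 (1.1 equiv), Pd(PPh3)4 (5 mol%), THF, reflux
Reagents that add atoms: hexabutylditin, CCCC[Sn](CCCC)(CCCC)[Sn](CCCC)(CCCC)CCCC
Why: Palladium-catalysed stannylation of a vinyl bromide with a distannane (oxidative addition of the activated beta-bromo enoate to zerovalent palladium, Sn–Sn transmetallation, reductive elimination), a transformation established for 4-halofuranones.

Step 2
Reactants: 2 4-(tributylstannyl)furan-2(5H)-one; 3 (2E,6E)-farnesyl bromide ((2E,6E)-1-bromo-3,7,11-trimethyldodeca-2,6,10-triene)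
Product: 4 4-[(2E,6E)-3,7,11-trimethyldodeca-2,6,10-trien-1-yl]furan-2(5H)-one
Conditions: Pd2(dba)3 (2.5 mol%), P(2-furyl)3 (10 mol%), THF, 50 °C, no base
Reagents that add atoms: none
Why: Stille allyl–vinyl coupling, in which zerovalent palladium ionises 3 to a pi-allyl complex, the vinylstannane transmetallates and reductive elimination at the unsubstituted allyl terminus should give the linear skipped diene with the 2E alkene retained, while the base-free medium keeps the 1,4-diene out of conjugation with the lactone.

Step 3
Reactants: 4 4-[(2E,6E)-farnesyl]furan-2(5H)-one; 5 methyl vinyl ketone (but-3-en-2-one)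
Product: 7 (3aR,7aR)-3a-[(2E,6E)-3,7,11-trimethyldodeca-2,6,10-trien-1-yl]-3a,6,7,7a-tetrahydro-1-benzofuran-2,5(3H,4H)-dione, via mono-adduct (5R)-5-(3-oxobutyl)-4-[(2E,6E)-farnesyl]furan-2(5H)-one 6 (not isolated)
Conditions: 9-amino-9-deoxy-epi-quinine (20 mol%), salicylic acid (40 mol%), 5 (2 equiv, slow addition), toluene, 25 °C then 45 °C
Reagents that add atoms: none
Why: Proposed new method: the primary amine of the catalyst condenses with 5 to an iminium ion while its acid-buffered quinuclidine reversibly removes a ring C5 hydrogen of 4 (the future C7a) to give the 2-oxidofuran dienolate, whose gamma carbon adds to the iminium beta carbon (bond C7a–C7, giving 6 as its imine), after which the imine tautomerises to the methyl-side enamine, this adds to the butenolide beta carbon (bond C3a–C4), and hydrolysis frees 7 and the amine. The closest known reaction types are the amine-catalysed direct vinylogous Michael addition of butenolides to enones and intramolecular Michael closures of ketone enamines or enolates onto butenolide beta carbons that create quaternary centres, and what is new is their union in one two-component cascade. The cyclohexanone ring closes in a 6-(enolendo)-exo-trig mode, whereas the internal enamine could only close a four-membered ring and therefore returns through the enamine equilibrium. C7a is controlled by the catalyst, the protonated quinuclidine holding the dienolate in a hydrogen-bonded ion pair over one face of the covalently bound iminium ion so that a single enantioface of the gamma carbon is attacked. C3a is controlled by the substrate, because the four-atom tether anchored at C7a can reach the adjacent trigonal C3a only from its own face, which makes the ring fusion cis and C3a R once C7a is R. The step needs gamma rather than alpha attack and ring C5 rather than C1' deprotonation, both secured by the aromatic 2-oxidofuran character of the dienolate and the return to a conjugated butenolide after gamma attack, and it needs the farnesyl alkenes to stay untouched, which the soft, weakly basic amine salt medium should ensure.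

Step 4
Reactants: 7 (3aR,7aR)-3a-[(2E,6E)-farnesyl]-3a,6,7,7a-tetrahydro-1-benzofuran-2,5(3H,4H)-dione
Product: 8 (3aR,7aR)-3a-[(2E,6E)-3,7,11-trimethyldodeca-2,6,10-trien-1-yl]-5-(trimethylsilyloxy)-3a,4,7,7a-tetrahydro-1-benzofuran-2(3H)-one
Conditions: 7 added to LiN(i-Pr)2 (1.1 equiv) and Me3SiCl (1.5 equiv), THF, −78 °C; Et3N, pentane, filtration, used crude
Reagents that add atoms: chlorotrimethylsilane, C[Si](C)(C)Cl
Why: Kinetic enolisation with in situ silyl trapping, in which the ketone alpha-hydrogens are far more acidic than those of the lactone and the bulky amide should remove a C6 hydrogen in preference to the neopentyl C4 hydrogen next to quaternary C3a, any C4 regioisomer being harmless because it has no beta-hydrogen to lose and returns 7.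

Step 5
Reactants: 8 (3aR,7aR)-3a-[(2E,6E)-farnesyl]-5-(trimethylsilyloxy)-3a,4,7,7a-tetrahydro-1-benzofuran-2(3H)-one
Product: 9 (3aR,7aR)-3a-[(2E,6E)-3,7,11-trimethyldodeca-2,6,10-trien-1-yl]-3a,7a-dihydro-1-benzofuran-2,5(3H,4H)-dione (CNP0400313.1)
Conditions: Pd(OAc)2 (1.1 equiv), MeCN, 25 °C
Reagents that add atoms: none
Why: Saegusa–Ito oxidation, in which divalent palladium exchanges with silicon to a palladium enolate bound at C6 and beta-hydride elimination of a C7 hydrogen releases the C6–C7 enone, the stereocentres at C3a and C7a taking no part and the trisubstituted farnesyl alkenes being poor ligands at room temperature.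

Compound list
1 | 4-bromofuran-2(5H)-one | O=C1C=C(Br)CO1 | starting material
2 | 4-(tributylstannyl)furan-2(5H)-one | CCCC[Sn](CCCC)(CCCC)C1=CC(=O)OC1 | intermediate
3 | (2E,6E)-farnesyl bromide | CC(C)=CCC/C(C)=C/CC/C(C)=C/CBr | starting material
4 | 4-[(2E,6E)-3,7,11-trimethyldodeca-2,6,10-trien-1-yl]furan-2(5H)-one | CC(C)=CCC/C(C)=C/CC/C(C)=C/CC1=CC(=O)OC1 | intermediate
5 | methyl vinyl ketone (but-3-en-2-one) | C=CC(C)=O | starting material
6 | (5R)-5-(3-oxobutyl)-4-[(2E,6E)-3,7,11-trimethyldodeca-2,6,10-trien-1-yl]furan-2(5H)-one (not isolated) | CC(C)=CCC/C(C)=C/CC/C(C)=C/CC1=CC(=O)O[C@@H]1CCC(C)=O | intermediate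
7 | (3aR,7aR)-3a-[(2E,6E)-3,7,11-trimethyldodeca-2,6,10-trien-1-yl]-3a,6,7,7a-tetrahydro-1-benzofuran-2,5(3H,4H)-dione (cis-fused) | CC(C)=CCC/C(C)=C/CC/C(C)=C/C[C@]12CC(=O)CC[C@H]1OC(=O)C2 | intermediate
8 | (3aR,7aR)-3a-[(2E,6E)-3,7,11-trimethyldodeca-2,6,10-trien-1-yl]-5-(trimethylsilyloxy)-3a,4,7,7a-tetrahydro-1-benzofuran-2(3H)-one | CC(C)=CCC/C(C)=C/CC/C(C)=C/C[C@]12CC(O[Si](C)(C)C)=CC[C@H]1OC(=O)C2 | intermediate
9 | (3aR,7aR)-3a-[(2E,6E)-3,7,11-trimethyldodeca-2,6,10-trien-1-yl]-3a,7a-dihydro-1-benzofuran-2,5(3H,4H)-dione | CC(C)=CCC/C(C)=C/CC/C(C)=C/C[C@]12CC(=O)C=C[C@H]1OC(=O)C2 | target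

Total step count: 5. Longest linear sequence: 5 steps (1 → 2 → 4 → 7 → 8 → 9).

Steps most likely to fail

Step 3. The cascade may stall after the first Michael addition because the primary-amine enamine is too weak a nucleophile for the beta,beta-disubstituted butenolide. The stalled mono-adduct may also lose its configuration at C7a through renewed gamma-deprotonation, and excess 5 may oligomerise or add a second time. The fallback separates the two bond formations into two known reactions. Setting out from 4 and 5, only the amine-catalysed direct vinylogous Michael addition is run, with the same chiral primary amine salt at 0–25 °C, and it is stopped at mono-adduct 6, which is now isolated. In a separate flask 6 is cyclised through its stoichiometric pyrrolidine enamine (pyrrolidine, AcOH, CH2Cl2, 25–40 °C, then aqueous NH4Cl), a Stork-enamine intramolecular Michael addition that no longer depends on turnover of the chiral catalyst. The route is rejoined at 7, and no compound outside the list is formed.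

Step 2. Reductive elimination may occur at the tertiary allyl terminus, the 2E alkene may scramble through syn–anti interconversion of the pi-allyl complex, or slow transmetallation of the electron-poor stannane may let the farnesyl unit homocouple or eliminate. The fallback reverses the roles of the partners. Setting out from 3, treatment with Bu3SnLi (THF, −78 °C) should give tributyl[(2E,6E)-3,7,11-trimethyldodeca-2,6,10-trien-1-yl]stannane F1. F1 is then coupled with bromide 1 (Pd(PPh3)4, LiCl, DMF, 80 °C). In this mode, the one used for Stille prenylations, zerovalent palladium inserts into the vinyl C–Br bond and the allyl group arrives by transmetallation, so no pi-allyl complex of the farnesyl unit is formed. The route is rejoined at 4, and step 1 is then not needed.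

Step 4. Deprotonation may compete at C4 or at the lactone C3 (the latter opening the way to retro-Michael ring opening), and the labile trimethylsilyl enol ether may hydrolyse before it is oxidised. The fallback sets out from 7 and dehydrogenates it directly with 2-iodoxybenzoic acid (IBX, DMSO/toluene, 65 °C). This reaction passes through the enol, so it needs neither a regioselective enolate nor a silyl enol ether. Because C3a is quaternary, only the C6–C7 side can lose hydrogen. The route is rejoined at 9, bypassing 8 and step 5, and no compound outside the list is formed.

Further compounds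
F0 | step 3 | none | none
F1 | step 2 | tributyl[(2E,6E)-3,7,11-trimethyldodeca-2,6,10-trien-1-yl]stannane | CC(C)=CCC/C(C)=C/CC/C(C)=C/C[Sn](CCCC)(CCCC)CCCC
F0 | step 4 | none | none
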